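| flask | substrate | coupling partner | temperature | remark | time |
|---|---|---|---|---|---|
| south | 0.013 M | 0.104 M | 95 °C | run made earlier |  |
| north | 0.019 M | 0.104 M | 115 °C | run made earlier |  |
| north-west | 0.026 M | 0.21 M | 95 °C | run made earlier |  |
| eta | 0.026 M | 0.104 M | 130 °C |  | 1.0 h |
| delta | 0.026 M | 0.104 M | 115 °C |  | 1.0 h |
| beta | 0.026 M | 0.104 M | 100 °C |  | 1.0 h |

- south (time / h: target / %, isomer of the product / %): 0.833: 5.4, 0; 1.33: 5.6, 0.8; 2.00: 11.8, 0; 3.00: 20.5, 7.1; 4.00: 30.1, 8.6
- north (time / min: target / %, isomer of the product / %): 15.0: 1.8, 0; 30.0: 7.2, 3.3; 40.0: 17.2, 6.2; 60.0: 35.2, 13.4; 80.0: 50.8, 24.1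
- north-west (time / h: target / %, isomer of the product / %): 0.250: 5.1, 0; 0.500: 26.0, 0.8; 1.00: 52.5, 6.7; 2.00: 59.2, 15.7; 4.00: 65.4, 25.9

(readings scatter by 1 percentage point)



* the best flask by share of target in all that became target or isomer of the product; "all alike" if 1.5 percentage points covers them all (eta / delta / beta / all alike)
* share of target in all that became target or isomer of the product, eta
* share of target in all that became target or isomer of the product, delta
* share of target in all that became target or isomer of the product, beta

The ratio c(isomer of the product)/c(target) is what to follow in this repeat. In the north-west run at 95 °C, the isomer climbs from 6.7 % to 15.7 % between 1.00 h and 2.00 h while the target stands in the fifties, so I read 0.161 /h. The same reading on the last interval of the north run at 115 °C gives 0.747 /h. That pair means an activation energy of about 91.1 kJ/mol, and at 100 °C it gives 0.240 /h: the leak, the isomer gained per hour per unit of target standing in the flask.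

Each flask starts with substrate and coupling partner, and target and isomer appear later. If target builds steadily, it has stood for about half the elapsed time, so the ratio is about half of the leak multiplied by the elapsed time. I ignore the lag, visible in the north run as 1.8 % of target at 15.0 min. The leak of eta comes out at 2.13 /h, so my selectivity at 1.0 h is 89.3 % for beta, 72.8 % for delta and 48.4 % for eta. Eta and beta differ in temperature, and my leak is larger for eta than for beta, so the bath is what not to touch.

The forecast names beta, with 85 % (75 % to 93 %) for beta, 71 % (61 % to 79 %) for delta and 55 % (38 % to 69 %) for eta, adding of eta that “the apparent slowing of isomerisation makes this uncertain”. My order is the same, but my numbers differ.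

The flask gives beta as best, with 86.7 %, 70.0 % and 58.6 % for beta, delta and eta.

    substrate + coupling partner + released group → target + 2 released group (k = 44.0 /M²/min, Ea = 40.0 kJ/mol)
    substrate + coupling partner → target + released group (k = 0.00650 /M/min, Ea = 96.0 kJ/mol)
    substrate ⇌ dormant form (K = 1.90, k = 0.0330 /min, Ea = 99.0 kJ/mol, ΔH = −45.0 kJ/mol)
    target ⇌ isomer of the product (K = 0.460, k = 0.00940 /min, Ea = 124 kJ/mol, ΔH = 18.0 kJ/mol)
    (constants at 100 °C)

In beta at 1.00 h, target is made 5.51 times faster than it is used up, while the dormant form holds 55.2 % of the substrate, which the share doesn't count. My leak gave a ratio of 0.120 there, and the flask holds 0.154. For beta stopped at 25 min, the leak gives a share of 95.2 %; the computed flask gives 92.4 %, with 3.71 % of target.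

The readings are calculated from invented constants, noise included.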